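The flavone is disconnected at C3 of ring C, the lone CH carbon lying between C2 and the C4 carbonyl. Taking C3 out contracts the pyranone to the furan ring of a 2-aryl-3-silyloxybenzofuran, whose furan C2=C3 bond carries two oxygen donors and is the most nucleophilic site in the molecule. In the key step dibromocarbene adds to that bond and the fused dibromocyclopropane opens, so that C2–C3, C3–C4 (flavone numbering) and the six-membered ring C form in one operation as a 3-bromoflavone. The precursor is the tert-butyldimethylsilyl enol ether of 5,6-dimethoxy-2-(2,3,4-trimethoxyphenyl)benzofuran-3-one, preferred to the trimethylsilyl ether because it resists tert-butoxide. Hydrogenolysis of C3–Br then gives the target.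

Key step: step 4

Remark on the chemistry: the silyl group is a spectator in the key step, so the precursor is made as its tert-butyldimethylsilyl ether 6 (same benzofuran skeleton, but more stable to tert-butoxide and to isolation than a trimethylsilyl ether). Compounds 4, 5 and 8 are racemic, and the target has no stereocentre.

Step 1
Reactants: 1 3,4-dimethoxyphenol; 2 2-(2,3,4-trimethoxyphenyl)acetic acid
Product: 3 1-(2-hydroxy-4,5-dimethoxyphenyl)-2-(2,3,4-trimethoxyphenyl)ethan-1-one
Conditions: BF3·OEt2 (neat, about 5 equiv), 85 °C, Ar; then aq. NaOAc, rt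
Reagents that add atoms: none
Why: Friedel–Crafts C-acylation of a phenol by an arylacetic acid in boron trifluoride etherate (the usual deoxybenzoin synthesis) should take place at C6 of 1, ortho to the hydroxyl and para to the 3-methoxy group, since the other ortho position is flanked by two oxygen substituents and the ortho-hydroxy ketone is held as a difluoroboron chelate until hydrolysis.

Step 2
Reactants: 3 1-(2-hydroxy-4,5-dimethoxyphenyl)-2-(2,3,4-trimethoxyphenyl)ethan-1-one
Product: 4 2-bromo-1-(2-hydroxy-4,5-dimethoxyphenyl)-2-(2,3,4-trimethoxyphenyl)ethan-1-one (racemic)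
Conditions: CuBr2 (2.1 equiv), EtOAc/CHCl3 1:1, reflux; filtered, concentrated, used crude
Reagents that add atoms: copper dibromide CuBr2, Br[Cu]Br
Why: α-Bromination of a ketone with copper dibromide proceeds through the copper-bound enol of the doubly activated benzylic CH2 group, which should react well before either methoxylated ring and stop at the monobromide; the new stereocentre is set without control (racemate) and disappears when this carbon becomes sp2 in 6.

Step 3
Reactants: 4 2-bromo-1-(2-hydroxy-4,5-dimethoxyphenyl)-2-(2,3,4-trimethoxyphenyl)ethan-1-one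
Product: 6 tert-butyl{[5,6-dimethoxy-2-(2,3,4-trimethoxyphenyl)-1-benzofuran-3-yl]oxy}dimethylsilane, via 2-arylbenzofuran-3(2H)-one 5 (not isolated)
Conditions: i-Pr2NEt (3.5 equiv), degassed CH2Cl2, 0 °C to rt, Ar; then TBSOTf (1.3 equiv), 0 °C
Reagents that add atoms: tert-butyldimethylsilyl trifluoromethanesulfonate, CC(C)(C)[Si](C)(C)OS(=O)(=O)C(F)(F)F
Why: The phenoxide should displace the activated benzylic α-bromide in an intramolecular Williamson etherification (5-exo-tet) to give benzofuranone 5, whose acidic C2–H is removed by the amine so that the silyl triflate traps the aromatic 3-hydroxybenzofuran form on oxygen (silyl enol ether formation) in the same flask, before air or unreacted 4 can intercept it.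

Step 4
Reactants: 6 tert-butyl{[5,6-dimethoxy-2-(2,3,4-trimethoxyphenyl)-1-benzofuran-3-yl]oxy}dimethylsilane; 7 bromoform
Product: 10 3-bromo-6,7-dimethoxy-2-(2,3,4-trimethoxyphenyl)-4H-chromen-4-one, via fused dibromocyclopropane 8 (not isolated), via 4-silyloxybenzopyrylium bromide 9 (not isolated)
Conditions: KOtBu (solid, 2.5 equiv), CHBr3 (2.5 equiv, added slowly), toluene/hexane, −30 °C to rt, Ar; then aqueous work-up
Reagents that add atoms: bromoform 7, BrC(Br)Br
Why: Proposed new method: α-elimination of bromoform with KOtBu releases dibromocarbene, which should add in a concerted [2+1] cycloaddition to the furan C2=C3 bond of 6 to give the cis-fused dibromocyclopropane 8. Loss of the endo bromide is coupled to disrotatory opening of the cyclopropane bond common to both rings (cyclopropyl-to-allyl cation electrocyclic opening), which gives the 4-silyloxybenzopyrylium bromide 9, stabilised by O1 and the silyloxy oxygen, and bromide then takes the silyl group from oxygen (as the silyl bromide, hydrolysed on work-up) to leave the 4-pyranone 10. The nearest established reactions are the conversion of cyclic silyl enol ethers into ring-enlarged α-halo enones by dihalocarbenes and the Ciamician–Dennstedt carbene insertion into indoles and benzofurans; neither has been shown on a 3-silyloxybenzofuran. Ring C is closed by ring enlargement, the five-membered furan growing to the six-membered pyranone through this two-electron electrocyclic opening and not through an exo or endo cyclisation, and no stereocentre results because both ring-fusion carbons of 8 end as sp2 centres. The step needs the carbene to choose the enol ether bond over the two methoxylated benzene rings and needs the O–Si bond to last until the carbene has added; the first rests on the far higher nucleophilicity of the O–C=C–O unit towards an electrophilic carbene, the second on the bulky tert-butyldimethylsilyl group, solid KOtBu in a non-polar solvent and low temperature. Aromatisation to the pyrylium ion and then formation of the conjugated 4-pyranone pull the sequence forward.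

Step 5
Reactants: 10 3-bromo-6,7-dimethoxy-2-(2,3,4-trimethoxyphenyl)-4H-chromen-4-one
Product: 11 6,7-dimethoxy-2-(2,3,4-trimethoxyphenyl)-4H-chromen-4-one (target)
Conditions: H2 (1 atm), 10% Pd/C, Et3N (1.5 equiv), EtOAc/MeOH, rt
Reagents that add atoms: none
Why: Catalytic hydrogenolysis of the vinylic C3–Br bond over palladium on carbon, with triethylamine taking up the hydrogen bromide, should be much faster than saturation of the vinylogous-ester C2=C3 bond, so stopping after one equivalent of hydrogen should leave the flavone intact (hydrodehalogenation).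

Compound list
1 | 3,4-dimethoxyphenol | COc1ccc(O)cc1OC | starting material
2 | 2-(2,3,4-trimethoxyphenyl)acetic acid | COc1ccc(CC(=O)O)c(OC)c1OC | starting material
3 | 1-(2-hydroxy-4,5-dimethoxyphenyl)-2-(2,3,4-trimethoxyphenyl)ethan-1-one | COc1ccc(CC(=O)c2cc(OC)c(OC)cc2O)c(OC)c1OC | intermediate
4 | 2-bromo-1-(2-hydroxy-4,5-dimethoxyphenyl)-2-(2,3,4-trimethoxyphenyl)ethan-1-one (racemic) | COc1ccc(C(Br)C(=O)c2cc(OC)c(OC)cc2O)c(OC)c1OC | intermediate
5 | 5,6-dimethoxy-2-(2,3,4-trimethoxyphenyl)-1-benzofuran-3(2H)-one (racemic, not isolated) | COc1cc2OC(c3ccc(OC)c(OC)c3OC)C(=O)c2cc1OC | intermediate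
6 | tert-butyl{[5,6-dimethoxy-2-(2,3,4-trimethoxyphenyl)-1-benzofuran-3-yl]oxy}dimethylsilane | COc1cc2oc(-c3ccc(OC)c(OC)c3OC)c(O[Si](C)(C)C(C)(C)C)c2cc1OC | intermediate
7 | bromoform | BrC(Br)Br | starting material
8 | tert-butyl{[1,1-dibromo-4,5-dimethoxy-1a-(2,3,4-trimethoxyphenyl)-1a,6b-dihydro-1H-cyclopropa[b][1]benzofuran-6b-yl]oxy}dimethylsilane, i.e. 6 with a CBr2 bridge across furan C2 and C3 (cis-fused, racemic, one enantiomer drawn, not isolated) | COc1cc2O[C@]3(c4ccc(OC)c(OC)c4OC)C(Br)(Br)[C@]3(O[Si](C)(C)C(C)(C)C)c2cc1OC | intermediate
9 | 3-bromo-4-[(tert-butyldimethylsilyl)oxy]-6,7-dimethoxy-2-(2,3,4-trimethoxyphenyl)chromenylium bromide (not isolated) | COc1cc2[o+]c(-c3ccc(OC)c(OC)c3OC)c(Br)c(O[Si](C)(C)C(C)(C)C)c2cc1OC.[Br-] | intermediate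
10 | 3-bromo-6,7-dimethoxy-2-(2,3,4-trimethoxyphenyl)-4H-chromen-4-one | COc1cc2oc(-c3ccc(OC)c(OC)c3OC)c(Br)c(=O)c2cc1OC | intermediate
11 | 6,7-dimethoxy-2-(2,3,4-trimethoxyphenyl)-4H-chromen-4-one | COc1cc2oc(-c3ccc(OC)c(OC)c3OC)cc(=O)c2cc1OC | target

Total step count: 5. Longest linear sequence: 5 steps (from 1 or 2 to 11).

Steps most likely to fail

Step 4 (key step). The O–Si bond may be cleaved by tert-butoxide before the carbene arrives, after which the free enolate would be dibromomethylated at C2 without ring enlargement; cyclopropanation of the hindered, fully substituted double bond may also be too slow to compete with carbene decay. The fallback gives up the ring expansion and uses known flavone chemistry. Setting out from 1, acetylation with acetic acid in BF3·OEt2 at 85 °C should give 1-(2-hydroxy-4,5-dimethoxyphenyl)ethan-1-one F1. Claisen–Schmidt condensation of this ketone with purchased 2,3,4-trimethoxybenzaldehyde (COc1ccc(C=O)c(OC)c1OC; KOH, EtOH, rt) should give (E)-1-(2-hydroxy-4,5-dimethoxyphenyl)-3-(2,3,4-trimethoxyphenyl)prop-2-en-1-one F2. Oxidative cyclisation of this 2'-hydroxychalcone with catalytic iodine in DMSO at 130 °C should close ring C and come back to the route directly at the target 11.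

Step 2. Electrophilic bromination of ring B (C5, para to the 2-methoxy group) or of ring A may compete with the α-position. A second bromine may also enter, and the electron-rich benzylic bromide may be lost by solvolysis during isolation. The fallback brominates a preformed enol silane instead of the ketone. Setting out from 3, TMSOTf and Et3N in CH2Cl2 at 0 °C should silylate both the phenol and the enol to give (Z)-{[1-{4,5-dimethoxy-2-[(trimethylsilyl)oxy]phenyl}-2-(2,3,4-trimethoxyphenyl)ethenyl]oxy}trimethylsilane F3 (either alkene geometry serves). N-Bromosuccinimide in THF at −78 °C, where the arenes do not react, should then give 2-bromo-1-{4,5-dimethoxy-2-[(trimethylsilyl)oxy]phenyl}-2-(2,3,4-trimethoxyphenyl)ethan-1-one F4. Work-up with dilute aqueous citric acid should cleave the aryl silyl ether and return to the route at 4.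

Step 3. The enolisable benzofuranone may be oxidised at C2 by traces of air or C-alkylated by unreacted bromoketone before O-silylation is complete, and the silyl enol ether may hydrolyse in part on purification. The fallback passes through an air-stable enol ester. Setting out from crude 4, K2CO3 in degassed acetone at rt should close the furanone ring, and acetic anhydride added to the same flask should trap the enolate as 5,6-dimethoxy-2-(2,3,4-trimethoxyphenyl)-1-benzofuran-3-yl acetate F5, which can be crystallised and stored. MeLi (2 equiv, THF, −78 °C) should then release lithium 5,6-dimethoxy-2-(2,3,4-trimethoxyphenyl)-1-benzofuran-3-olate F6 in the absence of oxygen and of 4. TBSCl with DMPU should silylate it on oxygen and rejoin the route at 6.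

Further compounds
F1 | step 4 | 1-(2-hydroxy-4,5-dimethoxyphenyl)ethan-1-one | CC(=O)c1cc(OC)c(OC)cc1O
F2 | step 4 | (E)-1-(2-hydroxy-4,5-dimethoxyphenyl)-3-(2,3,4-trimethoxyphenyl)prop-2-en-1-one | COc1ccc(/C=C/C(=O)c2cc(OC)c(OC)cc2O)c(OC)c1OC
F3 | step 2 | (Z)-{[1-{4,5-dimethoxy-2-[(trimethylsilyl)oxy]phenyl}-2-(2,3,4-trimethoxyphenyl)ethenyl]oxy}trimethylsilane | COc1ccc(/C=C(\O[Si](C)(C)C)c2cc(OC)c(OC)cc2O[Si](C)(C)C)c(OC)c1OC
F4 | step 2 | 2-bromo-1-{4,5-dimethoxy-2-[(trimethylsilyl)oxy]phenyl}-2-(2,3,4-trimethoxyphenyl)ethan-1-one (racemic) | COc1ccc(C(Br)C(=O)c2cc(OC)c(OC)cc2O[Si](C)(C)C)c(OC)c1OC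
F5 | step 3 | 5,6-dimethoxy-2-(2,3,4-trimethoxyphenyl)-1-benzofuran-3-yl acetate | COc1cc2oc(-c3ccc(OC)c(OC)c3OC)c(OC(C)=O)c2cc1OC
F6 | step 3 | lithium 5,6-dimethoxy-2-(2,3,4-trimethoxyphenyl)-1-benzofuran-3-olate | COc1cc2oc(-c3ccc(OC)c(OC)c3OC)c([O-])c2cc1OC.[Li+]
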